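**Plan**

- Retrosynthetic cuts, in order: the second methyl on C8 (dearomative methylation), the C6–acyl bond (aryllithium plus Weinreb amide), the CH2–CH= bond of the 4-methylpent-3-enyl chain (B-alkyl Suzuki coupling), the C3=C4 alkene of ring B (ring-closing metathesis), and the aryl O–C2 bond (phenoxide plus bromomalonate).
- Enabling feature: C2 of ring B, the quaternary carbon on O1, carries the C3=C4 ring alkene and a chain whose first two carbons are CH2 groups. A C2 bearing methyl and two vinyl groups is therefore a prochiral stand-in: one vinyl becomes C3, the other becomes the two-carbon stub of the side chain.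
- Forward order: ring A is bought as 2-methylphloroglucinol. Formylation, bis-MOM protection, O-alkylation and three methylenations give the triene; ring B then closes by asymmetric metathesis. Side chain, acyl group and second C8 methyl follow, and ring A is dearomatised last.
- Stereochemistry: C2 (R) comes from the chiral molybdenum catalyst in the desymmetrising ring closure; the acyl stereocentre (R) is bought with (R)-2-methylbutanoic acid.

Key step: step 7

Assumption: the sense of induction of the biphenolate catalyst on this aryl ether cannot be assigned in advance, so the ligand antipode that delivers 2R is to be fixed by one trial with each enantiomer of the catalyst.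

**Step 1**
Reactants: 1 2-methylbenzene-1,3,5-triol (2-methylphloroglucinol)
Product: 3 2,4,6-trihydroxy-3-methylbenzaldehyde, via aryl iminium chloride 2 (not isolated)
Conditions: POCl3, DMF, EtOAc, 0 °C → rt; then H2O, 50 °C
Reagents that add atoms: N,N-dimethylformamide CN(C)C=O; water O
Why: Vilsmeier–Haack formylation, in which the chloroiminium ion attacks one of the two equivalent free positions of the electron-rich triol and hydrolysis of iminium 2 gives the aldehyde, the first formyl group deactivating the ring towards a second.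

**Step 2**
Reactants: 3 2,4,6-trihydroxy-3-methylbenzaldehyde
Product: 4 2-hydroxy-4,6-bis(methoxymethoxy)-3-methylbenzaldehyde
Conditions: MOMCl (2.1 equiv), i-Pr2NEt, CH2Cl2, 0 °C → rt
Reagents that add atoms: chloromethyl methyl ether COCCl
Why: Williamson-type O-alkylation in which the para phenol and the less hindered ortho phenol react first, while the hydroxyl wedged between the formyl and methyl groups should stay free because it is chelated to the carbonyl and is the most shielded.

**Step 3**
Reactants: 4 2-hydroxy-4,6-bis(methoxymethoxy)-3-methylbenzaldehyde; 5 diethyl 2-bromo-2-methylpropanedioate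
Product: 6 diethyl 2-[2-formyl-3,5-bis(methoxymethoxy)-6-methylphenoxy]-2-methylpropanedioate
Conditions: Cs2CO3, DMF, 60 °C
Reagents that add atoms: none
Why: Williamson ether synthesis (SN2) of the caesium phenoxide on the doubly carbonyl-activated tertiary bromide, the usual entry to 2-aryloxy-2-methylmalonates; the malonate has no alpha hydrogen and so cannot condense with the neighbouring aldehyde.

**Step 4**
Reactants: 6 diethyl 2-[2-formyl-3,5-bis(methoxymethoxy)-6-methylphenoxy]-2-methylpropanedioate
Product: 7 diethyl 2-[6-ethenyl-3,5-bis(methoxymethoxy)-2-methylphenoxy]-2-methylpropanedioate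
Conditions: Ph3PCH3Br, KN(SiMe3)2 (1.1 equiv), THF, −78 → 0 °C
Reagents that add atoms: methyltriphenylphosphonium bromide C[P+](c1ccccc1)(c1ccccc1)c1ccccc1.[Br-]
Why: Wittig methylenation, the unstabilised ylide adding to the aldehyde far faster than to the two hindered, non-enolisable esters, so that only the formyl group is converted.

**Step 5**
Reactants: 7 diethyl 2-[6-ethenyl-3,5-bis(methoxymethoxy)-2-methylphenoxy]-2-methylpropanedioate
Product: 8 2-[6-ethenyl-3,5-bis(methoxymethoxy)-2-methylphenoxy]-2-methylpropane-1,3-diol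
Conditions: LiAlH4, THF, 0 °C; aqueous NaOH work-up
Reagents that add atoms: none
Why: Hydride reduction of a 2,2-disubstituted malonate to the 1,3-diol by LiAlH4, the aryl ether, MOM acetals and styrene being inert to hydride.

**Step 6**
Reactants: 8 2-[6-ethenyl-3,5-bis(methoxymethoxy)-2-methylphenoxy]-2-methylpropane-1,3-diol
Product: 10 3,5-bis(methoxymethoxy)-2-methyl-1-[(3-methylpenta-1,4-dien-3-yl)oxy]-6-vinylbenzene, via dialdehyde 9 (not isolated)
Conditions: (COCl)2, DMSO, CH2Cl2, −78 °C; Et3N, −78 → −20 °C; then Ph3P=CH2 (from Ph3PCH3Br, KN(SiMe3)2, THF, excess), −78 °C → rt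
Reagents that add atoms: methyltriphenylphosphonium bromide C[P+](c1ccccc1)(c1ccccc1)c1ccccc1.[Br-]
Why: Swern oxidation followed in the same flask by double Wittig methylenation, which spares isolation of the non-enolisable but hydration- and deformylation-prone dialdehyde 9; the two arms are identical, so the product is achiral and should be kept cold to avoid sigmatropic rearrangement.

**Step 7**
Reactants: 10 3,5-bis(methoxymethoxy)-2-methyl-1-[(3-methylpenta-1,4-dien-3-yl)oxy]-6-vinylbenzene
Product: 11 (2R)-5,7-bis(methoxymethoxy)-2,8-dimethyl-2-vinyl-2H-chromene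
Conditions: Mo(N-2,6-i-Pr2C6H3)(CHCMe2Ph)[3,3'-di-tert-butyl-5,5',6,6'-tetramethylbiphenyl-2,2'-diolate], single enantiomer (5–10 mol%), C6H6, 22 → 50 °C, N2 sweep
Reagents that add atoms: none
Why: Catalytic enantioselective ring-closing olefin metathesis: the hexavalent molybdenum alkylidene exchanges onto a terminal alkene of 10, adds across the partner alkene in an intramolecular [2+2] step to a molybdacyclobutane, and cycloreversion forms the C3=C4 bond and expels ethene. The closest known reaction type is the desymmetrisation of achiral trienes to unsaturated cyclic tertiary ethers by molybdenum imido alkylidene biphenolates, applied here to an aryl ether. Ring B closes as a six-membered 2H-pyran by ring-closing metathesis, the new double bond lying inside the ring and cis by necessity. C2 becomes stereogenic when one of its two enantiotopic vinyl groups is drawn into the metallacycle, and the choice is made by the chiral pocket of the biphenolate and arylimido ligands, since the substrate is achiral. The step needs enantiotopic-group selectivity without later erosion: the C8 methyl and C5 OMOM groups flank the ether and styrene arms and hold them together, the quaternary C2 slows homodimerisation of the spare vinyl group, and the product can racemise only by ethene-mediated ring opening, which the nitrogen sweep should suppress. The untouched vinyl group remains as the handle for the side chain.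

**Step 8**
Reactants: 11 (2R)-5,7-bis(methoxymethoxy)-2,8-dimethyl-2-vinyl-2H-chromene; 12 1-bromo-2-methylprop-1-ene
Product: 14 (2R)-5,7-bis(methoxymethoxy)-2,8-dimethyl-2-(4-methylpent-3-en-1-yl)-2H-chromene, via alkylborane 13 (not isolated)
Conditions: 9-BBN dimer, THF, 0 °C → rt; then 12, PdCl2(dppf) (5 mol%), 3 M aq NaOH, THF, 60 °C
Reagents that add atoms: none
Why: Hydroboration followed by B-alkyl Suzuki–Miyaura coupling, 9-BBN adding anti-Markovnikov to the monosubstituted vinyl group much faster than to the cis-disubstituted conjugated ring alkene, and the primary alkylborane 13 coupling with the vinyl bromide under zerovalent palladium catalysis without touching C2.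

**Step 9**
Reactants: 15 (R)-2-methylbutanoic acid
Product: 17 (2R)-N-methoxy-N,2-dimethylbutanamide, via acyl imidazolide 16 (not isolated)
Conditions: CDI, CH2Cl2, 0 °C → rt; then MeNH(OMe)·HCl, rt
Reagents that add atoms: N,O-dimethylhydroxylamine hydrochloride CNOC.Cl
Why: Amide formation through the acyl imidazolide (carbonyldiimidazole coupling), a mild activation that does not ionise the alpha C–H, so the R configuration should be carried through.

**Step 10**
Reactants: 14 (2R)-5,7-bis(methoxymethoxy)-2,8-dimethyl-2-(4-methylpent-3-en-1-yl)-2H-chromene; 17 (2R)-N-methoxy-N,2-dimethylbutanamide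
Product: 19 (2R)-1-[(2R)-5,7-bis(methoxymethoxy)-2,8-dimethyl-2-(4-methylpent-3-en-1-yl)-2H-chromen-6-yl]-2-methylbutan-1-one, via aryllithium 18 (not isolated)
Conditions: n-BuLi, THF, 0 °C; then 17, −78 → 0 °C; sat. aq NH4Cl
Reagents that add atoms: none
Why: Directed ortho-metalation followed by Weinreb ketone synthesis, C6–H being the only ring hydrogen and lying between two OMOM directing groups, while the chelated tetrahedral adduct of 18 stops at the ketone stage and keeps the alpha stereocentre out of enolate chemistry.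

**Step 11**
Reactants: 19 (2R)-1-[(2R)-5,7-bis(methoxymethoxy)-2,8-dimethyl-2-(4-methylpent-3-en-1-yl)-2H-chromen-6-yl]-2-methylbutan-1-one
Product: 20 (2R)-1-[(2R)-5,7-dihydroxy-2,8-dimethyl-2-(4-methylpent-3-en-1-yl)-2H-chromen-6-yl]-2-methylbutan-1-one
Conditions: 3 M aq HCl, MeOH, rt → 40 °C
Reagents that add atoms: none
Why: Acid-catalysed acetal exchange (MOM cleavage) in methanol, both MOM ethers being ortho to the ketone and expected to cleave under mild acid that leaves the chromene, the trisubstituted alkene and the alpha stereocentre alone.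

**Step 12**
Reactants: 20 (2R)-1-[(2R)-5,7-dihydroxy-2,8-dimethyl-2-(4-methylpent-3-en-1-yl)-2H-chromen-6-yl]-2-methylbutan-1-one
Product: 21 (2R)-5-hydroxy-2,8,8-trimethyl-6-[(2R)-2-methylbutanoyl]-2-(4-methylpent-3-en-1-yl)-2H-chromen-7(8H)-one (CNP0313486.1)
Conditions: NaOMe, MeI, MeOH, 0 °C → rt
Reagents that add atoms: iodomethane CI
Why: Dearomative C-methylation of an acylphloroglucinol, the ambident phenoxide of 20 reacting at the methyl-bearing C8 (the only ring carbon without an acyl group) to give the gem-dimethyl cyclohexadienone whose C5 enol is hydrogen-bonded to the acyl carbonyl, with neither stereocentre involved.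

**Compound list**

1 | 2-methylbenzene-1,3,5-triol (2-methylphloroglucinol) | Cc1c(O)cc(O)cc1O | starting material
2 | N-[(2,4,6-trihydroxy-3-methylphenyl)methylidene]-N-methylmethanaminium chloride | C[N+](C)=Cc1c(O)cc(O)c(C)c1O.[Cl-] | intermediate
3 | 2,4,6-trihydroxy-3-methylbenzaldehyde | Cc1c(O)cc(O)c(C=O)c1O | intermediate
4 | 2-hydroxy-4,6-bis(methoxymethoxy)-3-methylbenzaldehyde | Cc1c(O)c(C=O)c(OCOC)cc1OCOC | intermediate
5 | diethyl 2-bromo-2-methylpropanedioate | CCOC(=O)C(C)(Br)C(=O)OCC | starting material
6 | diethyl 2-[2-formyl-3,5-bis(methoxymethoxy)-6-methylphenoxy]-2-methylpropanedioate | CCOC(=O)C(C)(Oc1c(C)c(OCOC)cc(OCOC)c1C=O)C(=O)OCC | intermediate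
7 | diethyl 2-[6-ethenyl-3,5-bis(methoxymethoxy)-2-methylphenoxy]-2-methylpropanedioate | CCOC(=O)C(C)(Oc1c(C)c(OCOC)cc(OCOC)c1C=C)C(=O)OCC | intermediate
8 | 2-[6-ethenyl-3,5-bis(methoxymethoxy)-2-methylphenoxy]-2-methylpropane-1,3-diol | C=Cc1c(OC(C)(CO)CO)c(C)c(OCOC)cc1OCOC | intermediate
9 | 2-[6-ethenyl-3,5-bis(methoxymethoxy)-2-methylphenoxy]-2-methylpropanedial | C=Cc1c(OC(C)(C=O)C=O)c(C)c(OCOC)cc1OCOC | intermediate
10 | 3,5-bis(methoxymethoxy)-2-methyl-1-[(3-methylpenta-1,4-dien-3-yl)oxy]-6-vinylbenzene | C=Cc1c(OC(C)(C=C)C=C)c(C)c(OCOC)cc1OCOC | intermediate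
11 | (2R)-5,7-bis(methoxymethoxy)-2,8-dimethyl-2-vinyl-2H-chromene | COCOc1cc(OCOC)c2C=C[C@@](C)(C=C)Oc2c1C | intermediate
12 | 1-bromo-2-methylprop-1-ene | CC(C)=CBr | starting material
13 | (2R)-2-[2-(9-borabicyclo[3.3.1]nonan-9-yl)ethyl]-5,7-bis(methoxymethoxy)-2,8-dimethyl-2H-chromene | COCOc1cc(OCOC)c2C=C[C@@](C)(CCB3C4CCCC3CCC4)Oc2c1C | intermediate
14 | (2R)-5,7-bis(methoxymethoxy)-2,8-dimethyl-2-(4-methylpent-3-en-1-yl)-2H-chromene | COCOc1cc(OCOC)c2C=C[C@@](C)(CCC=C(C)C)Oc2c1C | intermediate
15 | (R)-2-methylbutanoic acid | CC[C@@H](C)C(=O)O | starting material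
16 | (2R)-1-(1H-imidazol-1-yl)-2-methylbutan-1-one | CC[C@@H](C)C(=O)n1ccnc1 | intermediate
17 | (2R)-N-methoxy-N,2-dimethylbutanamide | CC[C@@H](C)C(=O)N(C)OC | intermediate
18 | [(2R)-5,7-bis(methoxymethoxy)-2,8-dimethyl-2-(4-methylpent-3-en-1-yl)-2H-chromen-6-yl]lithium | [Li]c1c(OCOC)c2C=C[C@@](C)(CCC=C(C)C)Oc2c(C)c1OCOC | intermediate
19 | (2R)-1-[(2R)-5,7-bis(methoxymethoxy)-2,8-dimethyl-2-(4-methylpent-3-en-1-yl)-2H-chromen-6-yl]-2-methylbutan-1-one | CC[C@@H](C)C(=O)c1c(OCOC)c2C=C[C@@](C)(CCC=C(C)C)Oc2c(C)c1OCOC | intermediate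
20 | (2R)-1-[(2R)-5,7-dihydroxy-2,8-dimethyl-2-(4-methylpent-3-en-1-yl)-2H-chromen-6-yl]-2-methylbutan-1-one | CC[C@@H](C)C(=O)c1c(O)c2C=C[C@@](C)(CCC=C(C)C)Oc2c(C)c1O | intermediate
21 | (2R)-5-hydroxy-2,8,8-trimethyl-6-[(2R)-2-methylbutanoyl]-2-(4-methylpent-3-en-1-yl)-2H-chromen-7(8H)-one | CC[C@@H](C)C(=O)C1=C(O)C2=C(O[C@](C)(CCC=C(C)C)C=C2)C(C)(C)C1=O | target

**Step count and risks**

Total step count: 12. Longest linear sequence: 11 steps (steps 1–8 and 10–12 from 2-methylphloroglucinol); step 9 is a one-step side branch.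

Steps most likely to fail:

1. Step 7. The catalyst may discriminate poorly between the two enantiotopic vinyl groups, or the ether and acetal oxygens may bind molybdenum and stall turnover. Fallback: starting from 10, ring closure with the achiral RuCl2(H2IMes)(PCy3)(=CHPh) (second-generation Grubbs catalyst) in CH2Cl2 at 40 °C should give racemic 5,7-bis(methoxymethoxy)-2,8-dimethyl-2-vinyl-2H-chromene F1. The enantiomers would then be separated by preparative HPLC on a cellulose tris(3,5-dimethylphenylcarbamate) stationary phase, and the 2R enantiomer rejoins the route as 11.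

2. Step 6. The dialdehyde may lose a formyl group or hydrate before both olefinations are complete. Fallback: starting from 8, the two arms are converted one at a time.
   - Monosilylation (NaH, TBSCl, THF) should give racemic 3-{[tert-butyl(dimethyl)silyl]oxy}-2-[6-ethenyl-3,5-bis(methoxymethoxy)-2-methylphenoxy]-2-methylpropan-1-ol F2.
   - Dess–Martin oxidation gives racemic 3-{[tert-butyl(dimethyl)silyl]oxy}-2-[6-ethenyl-3,5-bis(methoxymethoxy)-2-methylphenoxy]-2-methylpropanal F3.
   - Wittig methylenation gives racemic tert-butyl({2-[6-ethenyl-3,5-bis(methoxymethoxy)-2-methylphenoxy]-2-methylbut-3-en-1-yl}oxy)dimethylsilane F4.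
   - Bu4NF gives racemic 2-[6-ethenyl-3,5-bis(methoxymethoxy)-2-methylphenoxy]-2-methylbut-3-en-1-ol F5.
   - A second Dess–Martin oxidation gives racemic 2-[6-ethenyl-3,5-bis(methoxymethoxy)-2-methylphenoxy]-2-methylbut-3-enal F6.
   - A final Wittig methylenation returns the achiral triene 10.

3. Step 3. Substitution at the tertiary carbon by a doubly ortho-flanked, chelated phenoxide may be slow, letting bromine transfer to the ring or elimination take over. Fallback: starting from 4, the ether is made through a secondary bromide and the methyl group is added afterwards.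
   - Wittig methylenation with excess ylide should give 6-ethenyl-3,5-bis(methoxymethoxy)-2-methylphenol F7.
   - O-alkylation with diethyl bromomalonate (K2CO3, acetone) gives diethyl 2-[6-ethenyl-3,5-bis(methoxymethoxy)-2-methylphenoxy]propanedioate F8; with the aldehyde already converted, no benzofuran-forming condensation is possible.
   - C-methylation of the malonate (NaH, MeI, DMF) returns to the route at 7.

**Further compounds**

F1 | step 7 | racemic 5,7-bis(methoxymethoxy)-2,8-dimethyl-2-vinyl-2H-chromene | COCOc1cc(OCOC)c2C=CC(C)(C=C)Oc2c1C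
F2 | step 6 | racemic 3-{[tert-butyl(dimethyl)silyl]oxy}-2-[6-ethenyl-3,5-bis(methoxymethoxy)-2-methylphenoxy]-2-methylpropan-1-ol | C=Cc1c(OC(C)(CO)CO[Si](C)(C)C(C)(C)C)c(C)c(OCOC)cc1OCOC
F3 | step 6 | racemic 3-{[tert-butyl(dimethyl)silyl]oxy}-2-[6-ethenyl-3,5-bis(methoxymethoxy)-2-methylphenoxy]-2-methylpropanal | C=Cc1c(OC(C)(C=O)CO[Si](C)(C)C(C)(C)C)c(C)c(OCOC)cc1OCOC
F4 | step 6 | racemic tert-butyl({2-[6-ethenyl-3,5-bis(methoxymethoxy)-2-methylphenoxy]-2-methylbut-3-en-1-yl}oxy)dimethylsilane | C=Cc1c(OC(C)(C=C)CO[Si](C)(C)C(C)(C)C)c(C)c(OCOC)cc1OCOC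
F5 | step 6 | racemic 2-[6-ethenyl-3,5-bis(methoxymethoxy)-2-methylphenoxy]-2-methylbut-3-en-1-ol | C=Cc1c(OC(C)(C=C)CO)c(C)c(OCOC)cc1OCOC
F6 | step 6 | racemic 2-[6-ethenyl-3,5-bis(methoxymethoxy)-2-methylphenoxy]-2-methylbut-3-enal | C=Cc1c(OC(C)(C=C)C=O)c(C)c(OCOC)cc1OCOC
F7 | step 3 | 6-ethenyl-3,5-bis(methoxymethoxy)-2-methylphenol | C=Cc1c(O)c(C)c(OCOC)cc1OCOC
F8 | step 3 | diethyl 2-[6-ethenyl-3,5-bis(methoxymethoxy)-2-methylphenoxy]propanedioate | CCOC(=O)C(Oc1c(C)c(OCOC)cc(OCOC)c1C=C)C(=O)OCC
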